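(The runs are simulated from invented constants; the scatter is artificial.)

If every bit of substrate lost had turned into ring, c(ring) would equal the loss of substrate, so take that case as the mark and measure this flask against it.

| flask | substrate | activator | remark | time |
|---|---|---|---|---|
| elm | 10 mM | 10.5 mM | the very flask that is asked about, followed so far |  |
| flask | 10 mM | 10.5 mM |  | 10 d |

elm run (percent of the substrate charged)

| time / d | ring / % | substrate / % |
|---|---|---|
| 0.833 | 3.1 | 59.3 |
| 1.04 | 4.9 | 52.7 |
| 1.25 | 5.6 | 47.1 |
| 1.67 | 6.7 | 37.2 |
| 2.08 | 7.9 | 30.4 |
| 2.50 | 8.1 | 24.8 |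
| 3.00 | 7.7 | 20.0 |

(scatter of a reading: 0.5 percentage points)

1. when, up to 10 d, the flask holds most ring
2. the amount of ring, in percent of the substrate charged, at that time



Start with the elm reading at 2.50 d: c(substrate) stands at 24.8 %, so 75.2 % of the charge has gone, but c(ring) is 8.1 %. Call ring held over substrate lost the ring share (a selectivity); read here it is 10.8 %. The next reading is 7.7 %, but that drop of 0.4 percentage points is less than the scatter of 0.5 points, so the readings do not prove that the peak has passed. With 20.0 % of the substrate still there, a steady share would carry ring towards 10.8 % of the charge. So expect a peak between 8.1 % and 10.8 %, and put it after 3.00 d, though the readings give no close time.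

The forecast gives 2.5 d (2.1 d to 3 d) and 8 % (7.5 % to 8.7 %), holding that “a later rise is unlikely”.

The flask gives 3.51 d and 8.88 %.

    substrate + activator → activated form (k = 2.20 M⁻¹ h⁻¹)
    activated form → ring (k = 0.0210 h⁻¹)
    substrate + activated form → open dimer (k = 5.50 M⁻¹ h⁻¹)
    ring ⇌ isomer of the product (K = 4.50, k = 0.0340 h⁻¹)

At that peak the flask still holds 16.7 % of the substrate charged, so its ring share is 10.7 %; at 10.0 d it is 8.00 %. Now reckon the same share for the neighbour charged with 4.0 mM of substrate and the same activator: at 10.0 d it holds 12.8 % of ring with 0.853 % of substrate left, a share of 12.9 %, higher than in the flask, and its ring peak stands at 15.5 %.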